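The synthesis rests on cutting the flavan C4–C4a bond. In flavan ring A, C4a is the most electron-rich carbon (ortho to O1, para to O7). C4 is benzylic to ring D, the future flavonol A ring, and vicinal to O3, so C3–C4 can be carried as a trans-epoxide. Mild activation of the epoxy aryl ether lets C4a open the oxirane at C4 with inversion. That one operation forms C4–C4a, closes pyran ring C and sets C4 trans to O3, next to the preset 2,3-cis pair. The precursor comes from an enantioenriched chalcone epoxide. It holds O7/O8 in a diphenylmethylene ketal and keeps a bromine on ring D for the later flavonol annulation.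

Key step: step 9

Remarks on the chemistry
- Assumption: the target is read as (2R,3R,4S), that is 2,3-cis-3,4-trans. Poly-L-leucine is assumed to give the (αR,βS) sense known for the chalcone series; poly-D-leucine would give the mirror image.
- Flavan numbering (O1, C2, C3, C4, C4a, O7, O8) is used for the open-chain intermediates too. Rings A/B/C are the flavan rings, ring D is the bromoarene that becomes the flavonol A ring, and ring E is the flavonol B ring. Bn = benzyl.
- In bromides 12 and 13 the C4 descriptor reads R only because bromine raises the CIP rank of ring D. The spatial arrangement is that of the (4S) target.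
- Design of the precursor:
  - The O7/O8 ketal comes from pyrogallol in one step, keeps the O7 lone pair coplanar with ring A, removes a bulky group next to O1, and falls off in the final hydrogenolysis.
  - The bromine is a handle and also tempers cation character at C4.
  - All C–C bonds before the key step come from one aldol condensation.

Step 1
Reactants: 1 3,4,5-trihydroxybenzaldehyde
Product: 2 3,4,5-tris(benzyloxy)benzaldehyde
Conditions: BnBr, K2CO3, DMF, 60 °C, N2
Reagents that add atoms: benzyl bromide, BrCc1ccccc1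
Why: Williamson ether synthesis, in which the three phenoxides formed by K2CO3 are alkylated by benzyl bromide while the aldehyde is inert.

Step 2
Reactants: 2 3,4,5-tris(benzyloxy)benzaldehyde
Product: 3 2-bromo-3,4,5-tris(benzyloxy)benzaldehyde
Conditions: NBS (1.05 equiv), MeCN–CH2Cl2, 0 °C to rt, dark
Reagents that add atoms: N-bromosuccinimide, O=C1CCC(=O)N1Br
Why: Electrophilic aromatic bromination, in which C2 and C6 are equivalent and each has an ortho and a para benzyloxy donor, so one equivalent of NBS under ionic conditions should give a single monobromide and spare the benzylic CH2 groups.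

Step 3
Reactants: 4 3',4'-dihydroxyacetophenone
Product: 5 1-[3,4-bis(benzyloxy)phenyl]ethanone
Conditions: BnBr, K2CO3, DMF, 60 °C
Reagents that add atoms: benzyl bromide, BrCc1ccccc1
Why: Williamson ether synthesis on the two phenoxides, with the methyl ketone untouched by the weak base.

Step 4
Reactants: 3 2-bromo-3,4,5-tris(benzyloxy)benzaldehyde; 5 1-[3,4-bis(benzyloxy)phenyl]ethanone
Product: 6 (E)-1-[3,4-bis(benzyloxy)phenyl]-3-[2-bromo-3,4,5-tris(benzyloxy)phenyl]prop-2-en-1-one
Conditions: KOH, EtOH–THF, rt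
Reagents that add atoms: none
Why: Claisen–Schmidt condensation, in which the methyl ketone enolate adds to the non-enolisable aldehyde and E1cB loss of water gives the conjugated (E)-enone as the thermodynamic isomer.

Step 5
Reactants: 6 (E)-chalcone
Product: 7 [3,4-bis(benzyloxy)phenyl]{(2R,3S)-3-[2-bromo-3,4,5-tris(benzyloxy)phenyl]oxiran-2-yl}methanone
Conditions: poly-L-leucine, urea·H2O2, DBU, THF, rt
Reagents that add atoms: urea–hydrogen peroxide, NC(N)=O.OO
Why: Juliá–Colonna epoxidation (asymmetric Weitz–Scheffer reaction), in which hydroperoxide adds to the enone bound at the helical polypeptide and closes to the trans-(αR,βS)-oxirane, so C3 and the pre-inversion configuration of C4 are set in the only enantioselective event of the route and recrystallisation can raise the enantiomeric purity.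

Step 6
Reactants: 7 (2R,3S)-epoxy ketone
Product: 8 (S)-[3,4-bis(benzyloxy)phenyl]{(2S,3S)-3-[2-bromo-3,4,5-tris(benzyloxy)phenyl]oxiran-2-yl}methanol (erythro)
Conditions: Zn(BH4)2, Et2O–CH2Cl2, −78 to −30 °C; H2O
Reagents that add atoms: none
Why: Chelation-controlled hydride reduction of an α,β-epoxy ketone, in which zinc ties the carbonyl O to the oxirane O and hydride enters from the face away from C4, which should give the erythro alcohol with (S)-C2 and leave oxirane and aryl bromide intact.

Step 7
Reactants: 9 pyrogallol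
Product: 10 2,2-diphenyl-1,3-benzodioxol-4-ol
Conditions: Ph2CCl2 (1 equiv), Ph2O, 170 °C
Reagents that add atoms: dichlorodiphenylmethane, ClC(Cl)(c1ccccc1)c1ccccc1
Why: Ketalisation of a catechol unit with a gem-dichloride, in which two adjacent hydroxyls close the five-membered ring, only one ketal can form, and the third hydroxyl stays free as the future O1.

Step 8
Reactants: 8 erythro epoxy alcohol; 10 2,2-diphenyl-1,3-benzodioxol-4-ol
Product: 11 4-{(R)-[3,4-bis(benzyloxy)phenyl][(2R,3S)-3-(2-bromo-3,4,5-tris(benzyloxy)phenyl)oxiran-2-yl]methoxy}-2,2-diphenyl-1,3-benzodioxole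
Conditions: PPh3, DIAD, toluene, 0 °C to rt
Reagents that add atoms: none
Why: Mitsunobu etherification, in which the phenoxide displaces the alkoxyphosphonium group in an SN2 step that inverts (S)-C2 to the (R)-C2 of the target, while the electron-withdrawing oxirane next to C2 and the non-polar solvent hold back ionisation.

Step 9
Reactants: 11 trans-epoxy aryl ether
Product: 12 (2R,3R,4R)-2-[3,4-bis(benzyloxy)phenyl]-4-[2-bromo-3,4,5-tris(benzyloxy)phenyl]-7,8-(diphenylmethylenedioxy)chroman-3-ol (2,3-cis-3,4-trans)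
Conditions: HFIP–CH2Cl2 (3:1, 0.01 M), 0 °C to rt
Reagents that add atoms: none
Why: Hydrogen bonding by HFIP polarises the benzylic C4–O bond of the trans-oxirane, C4a of ring A attacks C4 from the rear in an SN2-like Friedel–Crafts alkylation, and rearomatisation hands the proton to O3, so the step is a pure isomerisation. The closest known reaction type is the intramolecular Friedel–Crafts epoxy–arene cyclisation of trans-3-arylglycidyl aryl ethers to trans-4-arylchroman-3-ols, applied here to a glycidyl ether that also carries ring B on C2. Pyran ring C closes in the 6-endo-tet mode through a half-chair that places O3 and ring D trans, which is the geometry an anti opening demands. C4 is the only new stereocentre and is controlled by inversion at the oxirane carbon (3,4-trans), while C2 and C3 are not involved and keep the 2,3-cis relation. The step needs 6-endo over 5-exo opening, secured because only C4 is benzylic, and ring A over ring B as nucleophile, secured because C4a has two donors (O1 ortho, coplanar dioxole O7 para) whereas C6' of ring B has one and could reach C4 only through a strained 5-endo geometry. It also needs inversion instead of free ionisation and an intact C2–O1 bond, secured by the ortho bromine, the two meta oxygens and the twisted para oxygen of ring D, which keep the C4 cation from becoming free, and by the absence of any strong acid.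

Step 10
Reactants: 12 4-arylchroman-3-ol
Product: 13 (2R,3R,4R)-3-(benzyloxy)-2-[3,4-bis(benzyloxy)phenyl]-4-[2-bromo-3,4,5-tris(benzyloxy)phenyl]-7,8-(diphenylmethylenedioxy)chroman
Conditions: NaH, BnBr, TBAI (cat), DMF, 0 °C to rt
Reagents that add atoms: benzyl bromide, BrCc1ccccc1
Why: Williamson ether synthesis on the sodium alkoxide of the axial C3 hydroxyl, which removes the only acidic proton before the organolithium step and adds a group that leaves in the final hydrogenolysis.

Step 11
Reactants: 14 benzyloxyacetyl chloride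
Product: 15 2-(benzyloxy)-N-methoxy-N-methylacetamide
Conditions: MeNH(OMe)·HCl, K2CO3, CH2Cl2–H2O, 0 °C
Reagents that add atoms: N,O-dimethylhydroxylamine hydrochloride, CNOC.Cl
Why: Schotten–Baumann acylation of N,O-dimethylhydroxylamine gives the Weinreb amide.

Step 12
Reactants: 13 3-O-benzyl bromide; 15 Weinreb amide
Product: 17 2-(benzyloxy)-1-{2,3,4-tris(benzyloxy)-6-[(2R,3R,4S)-3-(benzyloxy)-2-(3,4-bis(benzyloxy)phenyl)-7,8-(diphenylmethylenedioxy)chroman-4-yl]phenyl}ethanone, via aryllithium 16 (not isolated)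
Conditions: n-BuLi, THF, −78 °C; 15, −78 to −30 °C; AcOH quench
Reagents that add atoms: none
Why: Bromine–lithium exchange followed by Weinreb ketone synthesis, in which exchange at −78 °C outruns benzylic deprotonation, the neighbouring benzyloxy oxygen stabilises the aryllithium, and the chelated tetrahedral adduct stops the addition at the ketone stage.

Step 13
Reactants: 17 α-benzyloxy ketone
Product: 18 2-(benzyloxy)-1-{3,4-bis(benzyloxy)-2-hydroxy-6-[(2R,3R,4S)-3-(benzyloxy)-2-(3,4-bis(benzyloxy)phenyl)-7,8-(diphenylmethylenedioxy)chroman-4-yl]phenyl}ethanone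
Conditions: MgBr2·OEt2, toluene–Et2O, 70 °C; H2O
Reagents that add atoms: none
Why: Chelation-assisted ether cleavage, in which magnesium bridges the ketone O and the ortho benzyloxy O and bromide removes that benzyl group by SN2 with the chelated phenoxide as leaving group, while the unchelated aryl benzyl ethers, the alkyl benzyl ethers (poorer leaving groups) and the ketal (no SN2-accessible carbon) should stay.

Step 14
Reactants: 18 ortho-hydroxy ketone; 19 3,4-bis(benzyloxy)benzoic acid
Product: 21 aryl 3,4-bis(benzyloxy)benzoate of 18, via aroyl chloride 20 (not isolated)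
Conditions: 19, (COCl)2, DMF (cat), CH2Cl2; then 18, Et3N, DMAP (cat), CH2Cl2, 0 °C to rt
Reagents that add atoms: none
Why: Acid chloride formation followed by DMAP-catalysed O-acylation of the only free hydroxyl in 18.

Step 15
Reactants: 21 aryl ester
Product: 23 fully protected flavonol–flavan (3-benzyloxychromone), via 1,3-diketone 22 (not isolated)
Conditions: LiHMDS (2.5 equiv), THF, −78 to 0 °C; AcOH; then TsOH·H2O (cat), toluene, 60 °C
Reagents that add atoms: none
Why: Baker–Venkataraman rearrangement and cyclodehydration, in which the lithium enolate of the α-benzyloxy ketone takes over the aroyl group through a six-membered transition state and mild acid closes the freed phenol onto the new aryl ketone with loss of water, a path chosen because 6'-substituted 2'-hydroxychalcones tend to give aurones on oxidative cyclisation.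

Step 16
Reactants: 23 fully protected flavonol–flavan
Product: 24 target, 5-[(2R,3R,4S)-2-(3,4-dihydroxyphenyl)-3,7,8-trihydroxychroman-4-yl]-2-(3,4-dihydroxyphenyl)-3,7,8-trihydroxy-4H-chromen-4-one
Conditions: H2 (1 atm), Pd(OH)2/C, THF–MeOH, rt, filtration under argon
Reagents that add atoms: none
Why: Catalytic hydrogenolysis, in which the eight O-benzyl groups and the diphenylmethylene ketal are benzylic C–O bonds that cleave over Pearlman's catalyst under conditions that in flavan-3-ol chemistry leave the C2–O1 bond, the chromone and the three stereocentres unchanged.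

Compound list
1 | 3,4,5-trihydroxybenzaldehyde | O=Cc1cc(O)c(O)c(O)c1 | starting material
2 | 3,4,5-tris(benzyloxy)benzaldehyde | O=Cc1cc(OCc2ccccc2)c(OCc2ccccc2)c(OCc2ccccc2)c1 | intermediate
3 | 2-bromo-3,4,5-tris(benzyloxy)benzaldehyde | O=Cc1cc(OCc2ccccc2)c(OCc2ccccc2)c(OCc2ccccc2)c1Br | intermediate
4 | 3',4'-dihydroxyacetophenone | CC(=O)c1ccc(O)c(O)c1 | starting material
5 | 1-[3,4-bis(benzyloxy)phenyl]ethanone | CC(=O)c1ccc(OCc2ccccc2)c(OCc2ccccc2)c1 | intermediate
6 | (E)-chalcone | O=C(/C=C/c1cc(OCc2ccccc2)c(OCc2ccccc2)c(OCc2ccccc2)c1Br)c1ccc(OCc2ccccc2)c(OCc2ccccc2)c1 | intermediate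
7 | (2R,3S)-epoxy ketone | Brc1c(OCc2ccccc2)c(OCc2ccccc2)c(OCc2ccccc2)cc1[C@@H]1O[C@H]1C(=O)c1ccc(OCc2ccccc2)c(OCc2ccccc2)c1 | intermediate
8 | erythro epoxy alcohol, (S)-carbinol, (2S,3S)-oxirane | Brc1c(OCc2ccccc2)c(OCc2ccccc2)c(OCc2ccccc2)cc1[C@@H]1O[C@H]1[C@@H](O)c1ccc(OCc2ccccc2)c(OCc2ccccc2)c1 | intermediate
9 | pyrogallol | Oc1cccc(O)c1O | starting material
10 | 2,2-diphenyl-1,3-benzodioxol-4-ol | Oc1cccc2OC(c3ccccc3)(c3ccccc3)Oc12 | intermediate
11 | trans-epoxy aryl ether, (R)-C2, (2R,3S)-oxirane (key-step precursor) | Brc1c(OCc2ccccc2)c(OCc2ccccc2)c(OCc2ccccc2)cc1[C@@H]1O[C@H]1[C@@H](c1ccc(OCc2ccccc2)c(OCc2ccccc2)c1)Oc1cccc2OC(c3ccccc3)(c3ccccc3)Oc12 | intermediate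
12 | 2,3-cis-3,4-trans 4-arylchroman-3-ol (key-step product) | Brc1c(OCc2ccccc2)c(OCc2ccccc2)c(OCc2ccccc2)cc1[C@H]1c2ccc3OC(c4ccccc4)(c4ccccc4)Oc3c2O[C@H](c2ccc(OCc3ccccc3)c(OCc3ccccc3)c2)[C@@H]1O | intermediate
13 | 3-O-benzyl ether of 12 | Brc1c(OCc2ccccc2)c(OCc2ccccc2)c(OCc2ccccc2)cc1[C@H]1c2ccc3OC(c4ccccc4)(c4ccccc4)Oc3c2O[C@H](c2ccc(OCc3ccccc3)c(OCc3ccccc3)c2)[C@@H]1OCc1ccccc1 | intermediate
14 | benzyloxyacetyl chloride | O=C(Cl)COCc1ccccc1 | starting material
15 | 2-(benzyloxy)-N-methoxy-N-methylacetamide | CON(C)C(=O)COCc1ccccc1 | intermediate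
16 | aryllithium from 13 | [Li]c1c(OCc2ccccc2)c(OCc2ccccc2)c(OCc2ccccc2)cc1[C@H]1c2ccc3OC(c4ccccc4)(c4ccccc4)Oc3c2O[C@H](c2ccc(OCc3ccccc3)c(OCc3ccccc3)c2)[C@@H]1OCc1ccccc1 | intermediate
17 | α-benzyloxy aryl ketone | O=C(COCc1ccccc1)c1c(OCc2ccccc2)c(OCc2ccccc2)c(OCc2ccccc2)cc1[C@H]1c2ccc3OC(c4ccccc4)(c4ccccc4)Oc3c2O[C@H](c2ccc(OCc3ccccc3)c(OCc3ccccc3)c2)[C@@H]1OCc1ccccc1 | intermediate
18 | ortho-hydroxy α-benzyloxy aryl ketone | O=C(COCc1ccccc1)c1c(O)c(OCc2ccccc2)c(OCc2ccccc2)cc1[C@H]1c2ccc3OC(c4ccccc4)(c4ccccc4)Oc3c2O[C@H](c2ccc(OCc3ccccc3)c(OCc3ccccc3)c2)[C@@H]1OCc1ccccc1 | intermediate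
19 | 3,4-bis(benzyloxy)benzoic acid | OC(=O)c1ccc(OCc2ccccc2)c(OCc2ccccc2)c1 | starting material
20 | 3,4-bis(benzyloxy)benzoyl chloride | ClC(=O)c1ccc(OCc2ccccc2)c(OCc2ccccc2)c1 | intermediate
21 | aryl 3,4-bis(benzyloxy)benzoate of 18 | O=C(COCc1ccccc1)c1c(OC(=O)c2ccc(OCc3ccccc3)c(OCc3ccccc3)c2)c(OCc2ccccc2)c(OCc2ccccc2)cc1[C@H]1c2ccc3OC(c4ccccc4)(c4ccccc4)Oc3c2O[C@H](c2ccc(OCc3ccccc3)c(OCc3ccccc3)c2)[C@@H]1OCc1ccccc1 | intermediate
22 | 2-benzyloxy-1,3-diketone (central carbon unassigned, enolisable) | O=C(C(OCc1ccccc1)C(=O)c1ccc(OCc2ccccc2)c(OCc2ccccc2)c1)c1c(O)c(OCc2ccccc2)c(OCc2ccccc2)cc1[C@H]1c2ccc3OC(c4ccccc4)(c4ccccc4)Oc3c2O[C@H](c2ccc(OCc3ccccc3)c(OCc3ccccc3)c2)[C@@H]1OCc1ccccc1 | intermediate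
23 | fully protected flavonol–flavan | O=c1c(OCc2ccccc2)c(-c2ccc(OCc3ccccc3)c(OCc3ccccc3)c2)oc2c(OCc3ccccc3)c(OCc3ccccc3)cc([C@H]3c4ccc5OC(c6ccccc6)(c6ccccc6)Oc5c4O[C@H](c4ccc(OCc5ccccc5)c(OCc5ccccc5)c4)[C@@H]3OCc3ccccc3)c12 | intermediate
24 | CNP0395591.1 | O=c1c(O)c(-c2ccc(O)c(O)c2)oc2c(O)c(O)cc([C@H]3c4ccc(O)c(O)c4O[C@H](c4ccc(O)c(O)c4)[C@@H]3O)c12 | target

Total step count: 16
Longest linear sequence: 13 steps (1, 2, 4, 5, 6, 8, 9, 10, 12, 13, 14, 15, 16)

Steps most likely to fail

Step 9.
- What may go wrong: partial ionisation at C4 so that the inversion pathway is lost, a 1,2-hydride shift of the activated oxirane (Meinwald-type rearrangement), or heterolysis of the C2–O1 bond.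
- Idea of the fallback: it replaces the stereospecific oxirane opening by a stereoconvergent benzylic substitution steered by a neighbouring group. It sets out from 11 and comes back at 12.
- Course: Lewis-acid-catalysed acetolysis of the oxirane (Ac2O, Er(OTf)3 cat, CH2Cl2, 0 °C) opens C4 and gives the (2R,3S,4R)-3,4-diacetate F1. Its C4 configuration does not matter for what follows. Catalytic TMSOTf in CH2Cl2 at −40 °C expels the C4 acetate with help from the C3 acetate. The resulting trans-1,3-dioxolan-2-ylium ion shields the O3 face, so ring A can attack C4 only anti to O3. This gives the 3,4-trans 3-O-acetate F2. Methanolysis (K2CO3, MeOH–THF) returns 12.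

Step 8.
- What may go wrong: partial ionisation of the activated para-alkoxybenzylic carbinol with erosion of the C2 configuration, or slow displacement at the hindered centre.
- Idea of the fallback: the C2–O1 bond is made before the oxirane exists, by asymmetric allylic substitution. It sets out from 10 and 3 and comes back at 11.
- Course:
  - Commercial caffeic acid is perbenzylated (BnBr, K2CO3) to benzyl (E)-3-[3,4-bis(benzyloxy)phenyl]acrylate F3.
  - DIBAL-H reduction gives the cinnamyl alcohol F4, and ClCO2Me with pyridine gives the methyl carbonate F5.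
  - Iridium/phosphoramidite-catalysed branched-selective allylic etherification with the phenoxide of 10, with the ligand enantiomer chosen for this sense, gives the (S)-allyl aryl ether F6.
  - Wittig methylenation of 3 gives the styrene F7.
  - Cross-metathesis of F6 with excess F7 (Hoveyda–Grubbs II, CH2Cl2, 40 °C) gives the (E)-alkene F8.
  - Shi epoxidation gives 11. It needs the L-sorbose-derived enantiomer of the ketone catalyst, because the required oxirane is antipodal to the (R,R) sense of the D-fructose ketone.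

Step 12.
- What may go wrong: the doubly ortho-substituted aryllithium may act as a base towards the α-CH2 of the amide, or the anion may move to a neighbouring benzylic CH2. Both end in protonation instead of acylation.
- Idea of the fallback: the two-carbon unit is built in two smaller additions. It sets out from 13 and comes back at 17.
- Course: aryllithium 16 is trapped with DMF, a small and non-enolisable electrophile, to give the aryl aldehyde F9. Benzyloxymethyllithium (BnOCH2SnBu3, n-BuLi, tin–lithium exchange, −78 °C) adds to give the carbinol F10. The configuration at its new centre is of no consequence. Dess–Martin oxidation gives 17.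

Further compounds
F1 | step 9 | (2R,3S,4R)-3,4-diacetate from acetolysis of 11 | Brc1c(OCc2ccccc2)c(OCc2ccccc2)c(OCc2ccccc2)cc1[C@@H](OC(C)=O)[C@@H](OC(C)=O)[C@@H](c1ccc(OCc2ccccc2)c(OCc2ccccc2)c1)Oc1cccc2OC(c3ccccc3)(c3ccccc3)Oc12
F2 | step 9 | 3-O-acetate of 12 | Brc1c(OCc2ccccc2)c(OCc2ccccc2)c(OCc2ccccc2)cc1[C@H]1c2ccc3OC(c4ccccc4)(c4ccccc4)Oc3c2O[C@H](c2ccc(OCc3ccccc3)c(OCc3ccccc3)c2)[C@@H]1OC(C)=O
F3 | step 8 | benzyl (E)-3-[3,4-bis(benzyloxy)phenyl]acrylate | O=C(OCc1ccccc1)/C=C/c1ccc(OCc2ccccc2)c(OCc2ccccc2)c1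
F4 | step 8 | (E)-3-[3,4-bis(benzyloxy)phenyl]prop-2-en-1-ol | OC/C=C/c1ccc(OCc2ccccc2)c(OCc2ccccc2)c1
F5 | step 8 | (E)-3-[3,4-bis(benzyloxy)phenyl]allyl methyl carbonate | COC(=O)OC/C=C/c1ccc(OCc2ccccc2)c(OCc2ccccc2)c1
F6 | step 8 | 4-{[(1S)-1-(3,4-bis(benzyloxy)phenyl)prop-2-en-1-yl]oxy}-2,2-diphenyl-1,3-benzodioxole | C=C[C@@H](c1ccc(OCc2ccccc2)c(OCc2ccccc2)c1)Oc1cccc2OC(c3ccccc3)(c3ccccc3)Oc12
F7 | step 8 | 2-bromo-3,4,5-tris(benzyloxy)styrene | C=Cc1cc(OCc2ccccc2)c(OCc2ccccc2)c(OCc2ccccc2)c1Br
F8 | step 8 | (S,E)-1,3-diarylallyl aryl ether | Brc1c(OCc2ccccc2)c(OCc2ccccc2)c(OCc2ccccc2)cc1/C=C/[C@@H](c1ccc(OCc2ccccc2)c(OCc2ccccc2)c1)Oc1cccc2OC(c3ccccc3)(c3ccccc3)Oc12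
F9 | step 12 | aryl aldehyde (CHO in place of Br of 13) | O=Cc1c(OCc2ccccc2)c(OCc2ccccc2)c(OCc2ccccc2)cc1[C@H]1c2ccc3OC(c4ccccc4)(c4ccccc4)Oc3c2O[C@H](c2ccc(OCc3ccccc3)c(OCc3ccccc3)c2)[C@@H]1OCc1ccccc1
F10 | step 12 | 1-aryl-2-(benzyloxy)ethanol (both carbinol epimers) | OC(COCc1ccccc1)c1c(OCc2ccccc2)c(OCc2ccccc2)c(OCc2ccccc2)cc1[C@H]1c2ccc3OC(c4ccccc4)(c4ccccc4)Oc3c2O[C@H](c2ccc(OCc3ccccc3)c(OCc3ccccc3)c2)[C@@H]1OCc1ccccc1
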